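**Retrosynthetic overview**
- Target ⇒ all-cis oxan-4-ol (equatorial OH): a Mitsunobu reaction with acetic acid installs the acetate and inverts C4 to the axial ester in one operation, leaving the phenols free.
- Oxane ring (the only ring made; both arenes are bought) ⇒ open-chain (3S,5S)-1,7-diarylheptane-3,5-diol: catechol → ortho-quinone → para-quinone methide, trapped by the C5 hydroxyl. This forms the benzylic C–O bond and the benzylic stereocentre (2,6-cis).
- anti-Diol ⇒ saturated 3,5-dione by Ru/(S)-BINAP hydrogenation; the anti-diol is pseudo-C2-symmetric, so one catalyst sets both centres without telling the two ends apart.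
- Dione ⇒ unsymmetrical curcuminoid ⇒ acetylacetone + vanillin + 5-hydroxyvanillin (two boron-templated aldol condensations, then C=C hydrogenation), the laboratory copy of the polyketide assembly of diarylheptanoids.

Assumption: the SMILES is read as the (2S,4S,6S) isomer, i.e. 2,6-cis with the 4-acetoxy group axial (trans to both ring substituents), and 5-hydroxyvanillin is taken as a commercial starting material.

**Route**

Step 1
Reactants: 1 vanillin (4-hydroxy-3-methoxybenzaldehyde); 2 acetylacetone (pentane-2,4-dione, 3 equiv)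
Product: 3 feruloylacetone, (E)-6-(4-hydroxy-3-methoxyphenyl)hex-5-ene-2,4-dione
Conditions: B2O3 (0.7 equiv), B(OnBu)3 (2 equiv), nBuNH2 (0.2 equiv), EtOAc, 80 °C; then 1 M HCl, 60 °C
Reagents that add atoms: none
Why: Pabon-type aldol condensation, in which boron chelation of the 1,3-diketone blocks Knoevenagel reaction at the central carbon so the amine-catalysed condensation occurs at a terminal methyl; excess 2 suppresses double condensation and the E-alkene is the thermodynamic product.

Step 2
Reactants: 3 feruloylacetone; 4 5-hydroxyvanillin (3,4-dihydroxy-5-methoxybenzaldehyde)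
Product: 5 (1E,6E)-1-(3,4-dihydroxy-5-methoxyphenyl)-7-(4-hydroxy-3-methoxyphenyl)hepta-1,6-diene-3,5-dione
Conditions: B2O3 (1.5 equiv), B(OnBu)3 (3 equiv), nBuNH2 (0.3 equiv), DMF, 80 °C; then 1 M HCl, 60 °C
Reagents that add atoms: none
Why: second Pabon aldol condensation at the remaining methyl group (standard route to unsymmetrical curcuminoids); the catechol is tied up reversibly as a borate during the reaction and released by the acidic hydrolysis.

Step 3
Reactants: 5 unsymmetrical curcuminoid
Product: 6 1-(3,4-dihydroxy-5-methoxyphenyl)-7-(4-hydroxy-3-methoxyphenyl)heptane-3,5-dione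
Conditions: H2 (1 atm), 10% Pd/C, EtOAc–MeOH 4:1, rt, stopped at 2 equiv H2
Reagents that add atoms: none
Why: heterogeneous catalytic hydrogenation of the two conjugated C=C bonds is much faster than reduction of the enolised 1,3-diketone or the arenes, as in curcumin → tetrahydrocurcumin.

Step 4
Reactants: 6 saturated 3,5-dione
Product: 9 (3S,5S)-1-(3,4-dihydroxy-5-methoxyphenyl)-7-(4-hydroxy-3-methoxyphenyl)heptane-3,5-diol, via 5-hydroxy-3-ketone 7 (not isolated), via 3-hydroxy-5-ketone 8 (not isolated)
Conditions: [RuCl(C6H6)((S)-BINAP)]Cl (1 mol%), H2 (80 atm), degassed MeOH, 50 °C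
Reagents that add atoms: none
Why: Noyori asymmetric hydrogenation of a 1,3-diketone, in which (S)-BINAP sets the first carbinol as S at whichever carbonyl reacts first (7 or 8) and the chelated, catalyst-matched second reduction gives the anti (3S,5S)-diol from both; the minor enantiomer of the first step is diverted into the separable syn isomer, which raises the ee of the anti product.

Step 5
Reactants: 9 (3S,5S)-diol
Product: 12 (2S,4R,6S)-2-(3,4-dihydroxy-5-methoxyphenyl)-6-[2-(4-hydroxy-3-methoxyphenyl)ethyl]oxan-4-ol (all-cis; all three substituents equatorial), via ortho-quinone 10 (not isolated), via para-quinone methide 11 (not isolated)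
Conditions: Ag2O (1.0 equiv, portionwise), 4 Å MS, MeCN (5 mM), 0 °C → rt, dark, Ar
Reagents that add atoms: none
Why: Proposed new method: Ag2O dehydrogenates only the catechol ring (far easier to oxidise than the guaiacol ring) to ortho-quinone 10, which tautomerises through its benzylic C–H to para-quinone methide 11; the C5 hydroxyl then adds to the methide carbon (6-exo oxa-1,6-addition; the C3 hydroxyl could only form an oxetane) through a chair with all substituents equatorial, and because the addition is reversible the 2,6-cis isomer accumulates, making the new benzylic centre S; the closest known reactions are Ag2O oxidation of 4-alkylcatechols and 4-alkyl-2,6-dimethoxyphenols to quinone methides and intramolecular alcohol trapping of para-quinone methides to 2-aryl cyclic ethers.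

Step 6
Reactants: 12 all-cis oxan-4-ol
Product: 13 (2S,4S,6S)-2-(3,4-dihydroxy-5-methoxyphenyl)-6-[2-(4-hydroxy-3-methoxyphenyl)ethyl]oxan-4-yl acetate (target, CNP0143286.2)
Conditions: PPh3 (1.5 equiv), DIAD (1.5 equiv), AcOH (3 equiv), THF, 0 °C → rt
Reagents that add atoms: acetic acid, CC(=O)O
Why: Mitsunobu reaction, in which the only aliphatic hydroxyl is activated as its oxyphosphonium ion and displaced by acetate in an SN2 step that inverts C4 (R → S, equatorial OH → axial OAc); phenols are not acylated under these conditions and acetic acid (pKa about 4.8) outcompetes them (pKa about 10) as the pronucleophile.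

**Compound list**
1 | vanillin (4-hydroxy-3-methoxybenzaldehyde) | COc1cc(C=O)ccc1O | starting material
2 | acetylacetone (pentane-2,4-dione) | CC(=O)CC(C)=O | starting material
3 | feruloylacetone, (E)-6-(4-hydroxy-3-methoxyphenyl)hex-5-ene-2,4-dione | COc1cc(/C=C/C(=O)CC(C)=O)ccc1O | intermediate
4 | 5-hydroxyvanillin (3,4-dihydroxy-5-methoxybenzaldehyde) | COc1cc(C=O)cc(O)c1O | starting material
5 | (1E,6E)-1-(3,4-dihydroxy-5-methoxyphenyl)-7-(4-hydroxy-3-methoxyphenyl)hepta-1,6-diene-3,5-dione | COc1cc(/C=C/C(=O)CC(=O)/C=C/c2cc(O)c(O)c(OC)c2)ccc1O | intermediate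
6 | 1-(3,4-dihydroxy-5-methoxyphenyl)-7-(4-hydroxy-3-methoxyphenyl)heptane-3,5-dione | COc1cc(CCC(=O)CC(=O)CCc2cc(O)c(O)c(OC)c2)ccc1O | intermediate
7 | (5S)-1-(3,4-dihydroxy-5-methoxyphenyl)-5-hydroxy-7-(4-hydroxy-3-methoxyphenyl)heptan-3-one | COc1cc(CC[C@H](O)CC(=O)CCc2cc(O)c(O)c(OC)c2)ccc1O | intermediate (not isolated)
8 | (5S)-7-(3,4-dihydroxy-5-methoxyphenyl)-5-hydroxy-1-(4-hydroxy-3-methoxyphenyl)heptan-3-one | COc1cc(CCC(=O)C[C@@H](O)CCc2cc(O)c(O)c(OC)c2)ccc1O | intermediate (not isolated)
9 | (3S,5S)-1-(3,4-dihydroxy-5-methoxyphenyl)-7-(4-hydroxy-3-methoxyphenyl)heptane-3,5-diol | COc1cc(CC[C@H](O)C[C@@H](O)CCc2cc(O)c(O)c(OC)c2)ccc1O | intermediate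
10 | ortho-quinone: 5-[(3S,5S)-3,5-dihydroxy-7-(4-hydroxy-3-methoxyphenyl)heptyl]-3-methoxycyclohexa-3,5-diene-1,2-dione | COc1cc(CC[C@H](O)C[C@@H](O)CCC2=CC(=O)C(=O)C(OC)=C2)ccc1O | intermediate (not isolated)
11 | para-quinone methide: 4-[(3S,5S)-3,5-dihydroxy-7-(4-hydroxy-3-methoxyphenyl)heptylidene]-2-hydroxy-6-methoxycyclohexa-2,5-dien-1-one | COc1cc(CC[C@H](O)C[C@@H](O)CC=C2C=C(O)C(=O)C(OC)=C2)ccc1O | intermediate (not isolated)
12 | (2S,4R,6S)-2-(3,4-dihydroxy-5-methoxyphenyl)-6-[2-(4-hydroxy-3-methoxyphenyl)ethyl]oxan-4-ol | COc1cc(CC[C@H]2C[C@@H](O)C[C@@H](c3cc(O)c(O)c(OC)c3)O2)ccc1O | intermediate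
13 | (2S,4S,6S)-2-(3,4-dihydroxy-5-methoxyphenyl)-6-[2-(4-hydroxy-3-methoxyphenyl)ethyl]oxan-4-yl acetate | COc1cc(CC[C@H]2C[C@H](OC(C)=O)C[C@@H](c3cc(O)c(O)c(OC)c3)O2)ccc1O | target

**Step count and risk**

Total steps: 6. Longest linear sequence: 6 (1/2 → 13).

The three steps most likely to fail:

Step 5 (oxidative cyclisation). The ortho-quinone may oligomerise or add nucleophiles on the ring before it tautomerises, and product 12 is itself a catechol that can be over-oxidised. The fallback sets out from 9 and comes back at 12, and it separates the oxidation from the ring closure. Oxidise 9 with Ag2O in methanol at 0 °C, so that the solvent, in vast excess, intercepts the quinone methide and gives the benzylic methyl ether (3R,5S)-1-(3,4-dihydroxy-5-methoxyphenyl)-7-(4-hydroxy-3-methoxyphenyl)-1-methoxyheptane-3,5-diol F1 as a mixture of C1 epimers (same spatial arrangement at C3 and C5 as in 9). After isolation, treat it with camphorsulfonic acid (10 mol%) in CH2Cl2–THF at rt. The para-hydroxybenzylic ether ionises and the C5 hydroxyl closes the ring in an SN1 etherification under thermodynamic control, giving 12 with loss of methanol.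

Step 6 (Mitsunobu on a triphenolic substrate). Competing elimination to the dihydropyran, phenol O-alkylation, or oxidation of the catechol by DIAD could erode the yield. The fallback sets out from 12 and comes back at 13, replacing the Mitsunobu by a sulfonate displacement on a phenol-masked substrate. Acetylate only the three phenols (Ac2O 3.3 equiv, K2CO3, acetone, 0 °C) to the phenolic tri-O-acetate F2, which keeps the equatorial 4-OH free. Convert it with MsCl/Et3N in CH2Cl2 at 0 °C into the equatorial 4-O-mesylate F3. Displace with CsOAc/18-crown-6 in toluene at 90 °C (SN2, inversion) to the axial tetraacetate F4. Finally cleave the three aryl acetates selectively with NH4OAc in MeOH at rt; the hindered secondary acetate survives and 13 results.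

Step 4 (Ru/BINAP hydrogenation with a free catechol). The catechol may bind the divalent ruthenium catalyst and stall it, or the anti:syn ratio may be lower than for simple diketones. The fallback sets out from 6 and comes back at 9, passing through 7 and 8 as isolated compounds instead of in-flask intermediates. Mono-reduce 6 with an (S)-selective ketoreductase (NADPH recycled with glucose/glucose dehydrogenase, pH 7 buffer containing ascorbate, 30 °C) to the mixture of ketols 7 and 8. Then carry out a hydroxyl-directed Evans–Saksena reduction (Me4NBH(OAc)3, MeCN–AcOH, −20 °C), which delivers hydride intramolecularly to give the anti-diol. Both regioisomeric ketols converge on the same (3S,5S)-diol 9, so the regiochemistry of the first reduction does not matter.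

Further compounds
F1 | step 5 | (3R,5S)-1-(3,4-dihydroxy-5-methoxyphenyl)-7-(4-hydroxy-3-methoxyphenyl)-1-methoxyheptane-3,5-diol (C1 epimers) | COc1cc(CC[C@H](O)C[C@@H](O)CC(OC)c2cc(O)c(O)c(OC)c2)ccc1O
F2 | step 6 | phenolic tri-O-acetate: 4-{2-[(2S,4R,6S)-6-(3,4-diacetoxy-5-methoxyphenyl)-4-hydroxyoxan-2-yl]ethyl}-2-methoxyphenyl acetate | COc1cc(CC[C@H]2C[C@@H](O)C[C@@H](c3cc(OC(C)=O)c(OC(C)=O)c(OC)c3)O2)ccc1OC(C)=O
F3 | step 6 | equatorial 4-O-mesylate: 4-{2-[(2S,4R,6S)-6-(3,4-diacetoxy-5-methoxyphenyl)-4-(methanesulfonyloxy)oxan-2-yl]ethyl}-2-methoxyphenyl acetate | COc1cc(CC[C@H]2C[C@@H](OS(C)(=O)=O)C[C@@H](c3cc(OC(C)=O)c(OC(C)=O)c(OC)c3)O2)ccc1OC(C)=O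
F4 | step 6 | axial tetraacetate: 4-{2-[(2S,4S,6S)-4-acetoxy-6-(3,4-diacetoxy-5-methoxyphenyl)oxan-2-yl]ethyl}-2-methoxyphenyl acetate | COc1cc(CC[C@H]2C[C@H](OC(C)=O)C[C@@H](c3cc(OC(C)=O)c(OC(C)=O)c(OC)c3)O2)ccc1OC(C)=O
F0 | step 4 | none | none
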